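Before any share I look at the time of the reading, because a reading is good to 1 percentage point whatever its size, and the last Q in ash, 43.3%, is more than the first Q in larch, 4.4%, so a late share wobbles less than an early one.

| flask | L | E | J | remark | time |
|---|---|---|---|---|---|
| larch | 0.034 M | 1.3 equiv | 2.5 mM | run made earlier |  |
| oak | 0.075 M | 1.3 equiv | 2.5 mM | run made earlier |  |
| ash | 0.050 M | 2 equiv | 2.5 mM | run made earlier |  |
| flask | 0.050 M | 1.30 equiv | 2.50 mM |  | 3.0 h |

| run | time / h | Q / % | D / % |
|---|---|---|---|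
| larch | 0.200 | 4.4 | 2.3 |
| larch | 0.333 | 7.0 | 5.8 |
| larch | 0.500 | 10.4 | 5.4 |
| larch | 0.833 | 15.3 | 10.7 |
| larch | 1.33 | 18.2 | 11.9 |
| larch | 2.50 | 27.8 | 16.5 |
| oak | 0.167 | 7.8 | 4.9 |
| oak | 0.500 | 18.2 | 13.0 |
| oak | 0.833 | 24.5 | 16.7 |
| oak | 1.33 | 31.5 | 23.7 |
| oak | 2.00 | 35.6 | 23.9 |
| oak | 2.50 | 40.3 | 24.9 |
| ash | 0.200 | 8.9 | 7.8 |
| ash | 0.333 | 12.7 | 10.6 |
| ash | 0.667 | 23.8 | 15.8 |
| ash | 1.33 | 32.7 | 23.6 |
| ash | 2.50 | 43.3 | 28.5 |

(standard deviation of a reading: 1 percentage point)

* share of Q in Q plus D at 2.0 min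
* share of Q in Q plus D at 3.0 h
* which of Q and D there is more of at 3.0 h

- a reading or a percentage of Q counts all its forms, free or not

I build the flask up by steps. Suppose first that L and E only make Q and D side by side. Both rates then come from the same pair, their ratio stays fixed, and Q's part of Q plus D is the same at every time. I therefore read it where the amounts are large. Adding the last readings of larch, oak and ash gives 61.4%, and this part, the selectivity, is my split s. The same count up to 0.333 h gives 56.5%, but on smaller sums, so I keep s for 2.0 min.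

Next I add a possible drift of the split, read from the late gains, which carry the scatter of the readings. Between 1.33 h and 2.50 h, pooled across larch, oak and ash, Q takes 73.0% of the gain. Going on to 3.0 h at that pace adds 9.36% to what stands, which lifts the share by 0.99 points. Last comes J, charged at 2.5 mM in larch, oak and ash alike, and I add nothing for it. My reckoning is 61.4% at 2.0 min and 62.4% at 3.0 h, with Q ahead.

The forecast gives 56% at 2.0 min, 62% at 3.0 h and Q in the lead: “So selectivity appears to drift up slowly.” My early share is higher than its figure.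

The flask gives 61.5% at 2.0 min and 61.0% at 3.0 h, with Q at 36.4% and D at 23.3%.

    L + J → G (k = 0.00885 /M/s)
    Z ⇌ Q, rate k2*(cs2 - [Q]) while solid is left; crystals form when [Q] > cs2 (solubility = 0.520 mM, k = 6.80 × 10⁻⁴ /s)
    L + E ⇌ D (K = 36.1 /M, k = 9.53 × 10⁻⁴ /M/s)
    L + E ⇌ Q (K = 11.0 /M, k = 0.00153 /M/s)

With the back reaction of Q to L + E struck out, the share at 3.0 h is 65.8%. In this flask, s times Q plus D gives 36.7% against the 36.4% of Q. In the same recipe with 0.085 M of L, s times Q plus D gives 45.0%, and that flask holds 45.1% of Q at 3.00 h.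

The readings were generated by integration from invented constants; scatter was added.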